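**Strategy.** Ring A, the cyclohexene that carries the ester on C2 and the formyl group on C1 (naphthalene numbering), is built last from a ring B cyclohexanone. The plan rests on disconnecting the C2=C3 alkene and the C1–C8a bond together: fluoride unmasks a regiodefined C8 silyl enol ether whose C4a carries a CH2–CHO arm; the C8a enolate adds to an alkylidene phosphonoacetate (C1 with the masked formyl group, C2 with the ester), and the phosphonate carbanion closes ring A on the C3 aldehyde by Horner–Wadsworth–Emmons olefination. The step exploits the 1,5-relationship of the C8 carbonyl and C3 across C8a–C4a–C4 and delivers the quaternary C8a and the enoate at once.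

Key step: step 10

Locants C1–C8a in the Why lines are those of the octahydronaphthalene skeleton of the target (ring A = C1–C4, C4a, C8a; ring B = C4a–C8a) and are used for all ring B intermediates.
Assumption: in step 1 the (S)-BINOL–titanium catalyst is taken to give the (1S)-carbinol; if the sense of induction is the opposite, (R)-BINOL is used.

Step 1
Reactants: 1 2-methylcyclohex-2-en-1-one
Product: 2 (1S)-2-methyl-1-(prop-2-en-1-yl)cyclohex-2-en-1-ol
Conditions: Sn(CH2CH=CH2)4 (1.5 equiv), Ti(OiPr)4 (0.3 equiv), (S)-BINOL (0.3 equiv), iPrOH (20 equiv), CH2Cl2, rt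
Reagents that add atoms: tetraallylstannane C=CC[Sn](CC=C)(CC=C)CC=C
Why: Titanium–BINOL-catalysed enantioselective 1,2-allylation of a ketone with an allylstannane should create the tertiary allylic carbinol, the chiral catalyst selecting one carbonyl face of the 2-substituted cyclic enone while the α-methyl group disfavours conjugate addition.

Step 2
Reactants: 2 (1S)-2-methyl-1-(prop-2-en-1-yl)cyclohex-2-en-1-ol
Product: 4 (2S,3S)-3-chloro-2-methyl-2-(prop-2-en-1-yl)cyclohexan-1-one, via tertiary chloro carbocation 3 (not isolated)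
Conditions: NCS (1.1 equiv), Ph3P=S (5 mol%), CH2Cl2, −20 → 0 °C
Reagents that add atoms: N-chlorosuccinimide O=C1CCC(=O)N1Cl
Why: Halonium-induced semipinacol rearrangement, in which Cl+ should add to C6 on the alkene face syn to the hydroxyl group (anti to allyl) to give the chloronium ion and its open tertiary cation at C5, and the antiperiplanar allyl group should shift suprafacially from the carbinol carbon (C4a) to C5 as the ketone forms, so that the carbinol configuration is relayed to the quaternary carbon and chlorine ends trans to allyl and cis to methyl.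

Step 3
Reactants: 4 (2S,3S)-3-chloro-2-methyl-2-(prop-2-en-1-yl)cyclohexan-1-one
Product: 6 (2S,3S)-3-chloro-2,6-dimethyl-2-(prop-2-en-1-yl)cyclohexan-1-one (both C6 epimers), via lithium enolate 5 (not isolated)
Conditions: LiN(iPr)2, THF, −78 °C; MeI, −78 → 0 °C
Reagents that add atoms: iodomethane CI
Why: Enolate alkylation that is regiospecific because the other α-carbon is quaternary (which also rules out E1cB loss of the chloride); the new center becomes planar in step 4, so its configuration does not matter.

Step 4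
Reactants: 6 (2S,3S)-3-chloro-2,6-dimethyl-2-(prop-2-en-1-yl)cyclohexan-1-one
Product: 7 (5S,6S)-5-chloro-2,6-dimethyl-6-(prop-2-en-1-yl)cyclohex-2-en-1-one
Conditions: IBX (2 equiv), DMSO/PhF, 70 °C
Reagents that add atoms: none
Why: IBX-mediated α,β-dehydrogenation of a ketone should give the endocyclic 2-methyl enone, since only one side of the carbonyl can enolise and the alkyl chloride and terminal alkene are inert to the reagent.

Step 5
Reactants: 7 (5S,6S)-5-chloro-2,6-dimethyl-6-(prop-2-en-1-yl)cyclohex-2-en-1-one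
Product: 8 ethyl 2-[(5S,6S)-5-chloro-1-hydroxy-2,6-dimethyl-6-(prop-2-en-1-yl)cyclohex-2-en-1-yl]acetate (both C1 epimers)
Conditions: EtOAc, LiN(iPr)2, THF, −78 °C; CeCl3; then 7, −78 °C; aq. NH4Cl
Reagents that add atoms: ethyl acetate CCOC(C)=O
Why: Aldol-type 1,2-addition of a cerium ester enolate to the hindered enone carbonyl (organocerium reagents favour carbonyl addition over conjugate addition and enolisation); the carbinol configuration is irrelevant because the center is destroyed in step 6.

Step 6
Reactants: 8 ethyl 2-[(5S,6S)-5-chloro-1-hydroxy-2,6-dimethyl-6-(prop-2-en-1-yl)cyclohex-2-en-1-yl]acetate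
Product: 9 ethyl 2-[(5S,6S)-5-chloro-2,6-dimethyl-3-oxo-6-(prop-2-en-1-yl)cyclohex-1-en-1-yl]acetate
Conditions: C5H5NH[CrO3Cl] (2.5 equiv), 4 Å molecular sieves, CH2Cl2, rt
Reagents that add atoms: none
Why: Babler–Dauben oxidative 1,3-transposition, in which the chromate ester of the tertiary allylic alcohol should undergo a [3,3] shift and oxidation, moving the oxygen to C8 and the alkene to C8a=C4a under non-basic conditions that the β-chloro ketone tolerates.

Step 7
Reactants: 9 ethyl 2-[(5S,6S)-5-chloro-2,6-dimethyl-3-oxo-6-(prop-2-en-1-yl)cyclohex-1-en-1-yl]acetate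
Product: 10 ethyl 2-[(1R,5S,6S)-5-chloro-3-{[dimethyl(phenyl)silyl]oxy}-2,6-dimethyl-6-(prop-2-en-1-yl)cyclohex-2-en-1-yl]acetate
Conditions: [(Ph3P)CuH]6 (5 mol%), PhMe2SiH (1.5 equiv), toluene, rt
Reagents that add atoms: dimethyl(phenyl)silane C[SiH](C)c1ccccc1
Why: Copper hydride-catalysed 1,4-hydrosilylation of the enone should give the regiodefined C8 silyl enol ether directly, with hydride delivered axially to C4a from the face opposite the pseudoaxial C5 methyl group and the C6 chlorine, which places C4a–H on the allyl face; chloride, ester and terminal alkene are inert to the copper hydride.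

Step 8
Reactants: 10 ethyl 2-[(1R,5S,6S)-5-chloro-3-{[dimethyl(phenyl)silyl]oxy}-2,6-dimethyl-6-(prop-2-en-1-yl)cyclohex-2-en-1-yl]acetate
Product: 11 2-[(1R,5S,6S)-5-chloro-3-{[dimethyl(phenyl)silyl]oxy}-2,6-dimethyl-6-(prop-2-en-1-yl)cyclohex-2-en-1-yl]acetaldehyde
Conditions: iBu2AlH (1.1 equiv), CH2Cl2, −78 °C; aq. KNaC4H4O6
Reagents that add atoms: none
Why: Partial reduction of the ester at −78 °C should stop at the aldehyde through the stable tetrahedral aluminate, leaving the silyl enol ether and the chloride untouched.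

Step 9
Reactants: 12 methyl 2-(diethoxyphosphoryl)acetate, 13 2,2-dimethoxyacetaldehyde
Product: 14 methyl 2-(diethoxyphosphoryl)-4,4-dimethoxybut-2-enoate (E/Z mixture)
Conditions: piperidine (cat.), AcOH (cat.), toluene, reflux, Dean–Stark
Reagents that add atoms: none
Why: Knoevenagel condensation of the phosphonoacetate with a non-enolisable aldehyde, driven by azeotropic removal of water, should give the doubly activated alkylidene phosphonoacetate, whose alkene geometry is of no consequence.

Step 10
Reactants: 11 2-[(1R,5S,6S)-5-chloro-3-{[dimethyl(phenyl)silyl]oxy}-2,6-dimethyl-6-(prop-2-en-1-yl)cyclohex-2-en-1-yl]acetaldehyde, 14 methyl 2-(diethoxyphosphoryl)-4,4-dimethoxybut-2-enoate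
Product: 17 methyl (1R,4aR,5S,6S,8aS)-6-chloro-1-(dimethoxymethyl)-5,8a-dimethyl-8-oxo-5-(prop-2-en-1-yl)-1,4,4a,5,6,7,8,8a-octahydronaphthalene-2-carboxylate, via tetrabutylammonium C8a enolate 15 (not isolated), via phosphonate-stabilised Michael adduct carbanion 16 (not isolated)
Conditions: Bu4N[Ph3SiF2] (1.1 equiv), 14 (2.5 equiv), THF, −40 °C → rt; 11 added slowly
Reagents that add atoms: none
Why: Fluoride cleaves the O–Si bond to give the regiodefined ammonium enolate, which should add through C8a to the alkylidene phosphonoacetate; the phosphonate carbanion so formed attacks the tethered C3 aldehyde and expels diethyl phosphate, so C1–C8a and C2=C3 form in one flask. The closest known reaction type is the tandem Michael/intramolecular Horner–Wadsworth–Emmons annulation of carbon nucleophiles carrying a pendant aldehyde with 2-phosphonoacrylates, which gives cyclohexene-1-carboxylates. Ring A closes in the olefination by a 6-(enolexo)-exo-trig attack of C2 on the C3 carbonyl. C8a is set by substrate control, since the β face of the enolate is shielded by the C4a side chain, the axial C5 methyl group and the C6 chlorine, so the acceptor enters trans to the C4a arm and a trans ring fusion results; C1 is expected to be set in the ring closure, where a reversible Michael addition feeds a chair transition state in which C1–H eclipses the planar carbanion (minimal allylic 1,3-strain) and the dimethoxymethyl group becomes equatorial. The step needs C-alkylation at C8a in the presence of an enolisable aldehyde and a β-chlorine; the regiodefined silyl enol ether, slow addition of 11 to excess acceptor, and the poor alignment of the equatorial C–Cl bond for E1cB loss are relied on for this.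

Step 11
Reactants: 17 methyl (1R,4aR,5S,6S,8aS)-6-chloro-1-(dimethoxymethyl)-5,8a-dimethyl-8-oxo-5-(prop-2-en-1-yl)-1,4,4a,5,6,7,8,8a-octahydronaphthalene-2-carboxylate
Product: 18 methyl (1R,4aR,5S,6S,8S,8aS)-6-chloro-1-(dimethoxymethyl)-8-hydroxy-5,8a-dimethyl-5-(prop-2-en-1-yl)-1,4,4a,5,6,7,8,8a-octahydronaphthalene-2-carboxylate
Conditions: LiBH(sBu)3, THF, −78 °C; aq. NH4Cl
Reagents that add atoms: none
Why: The hindered trialkylborohydride should attack the C8 ketone along the equatorial trajectory, because the axial approach is blocked by the syn-axial hydrogens at C1, C4a and C6, giving the axial 8-hydroxyl group trans to the C8a methyl group; the enoate and the chloride are not reduced at −78 °C.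

Step 12
Reactants: 18 methyl (1R,4aR,5S,6S,8S,8aS)-6-chloro-1-(dimethoxymethyl)-8-hydroxy-5,8a-dimethyl-5-(prop-2-en-1-yl)-1,4,4a,5,6,7,8,8a-octahydronaphthalene-2-carboxylate, 19 2-methylbut-3-en-2-ol
Product: 20 methyl (1R,4aR,5S,6S,8S,8aS)-6-chloro-1-(dimethoxymethyl)-8-hydroxy-5-[(2E)-4-hydroxy-4-methylpent-2-en-1-yl]-5,8a-dimethyl-1,4,4a,5,6,7,8,8a-octahydronaphthalene-2-carboxylate
Conditions: 19 (10 equiv), second-generation Hoveyda–Grubbs catalyst RuCl2(=CH–C6H4-2-OiPr)(H2IMes) (5 mol%), CH2Cl2, 40 °C
Reagents that add atoms: none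
Why: Olefin cross-metathesis of the terminal allyl group with a tertiary allylic alcohol used in excess should give the (E)-alkene under thermodynamic control with loss of ethene, while the trisubstituted enoate does not take part.

Step 13
Reactants: 20 methyl (1R,4aR,5S,6S,8S,8aS)-6-chloro-1-(dimethoxymethyl)-8-hydroxy-5-[(2E)-4-hydroxy-4-methylpent-2-en-1-yl]-5,8a-dimethyl-1,4,4a,5,6,7,8,8a-octahydronaphthalene-2-carboxylate
Product: 21 methyl (1R,4aR,5S,6S,8S,8aS)-6-chloro-1-formyl-8-hydroxy-5-[(2E)-4-hydroxy-4-methylpent-2-en-1-yl]-5,8a-dimethyl-1,4,4a,5,6,7,8,8a-octahydronaphthalene-2-carboxylate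
Conditions: PPTS (cat.), acetone/H2O (10:1), rt
Reagents that add atoms: water O
Why: Mild acid-catalysed acetal hydrolysis should release the aldehyde without touching C1, whose configuration was fixed at the acetal stage; weak acid at room temperature avoids epimerisation of the β,γ-unsaturated aldehyde and ionisation of the tertiary allylic alcohol.

**Compound list**

1 | 2-methylcyclohex-2-en-1-one | CC1=CCCCC1=O | starting material
2 | (1S)-2-methyl-1-(prop-2-en-1-yl)cyclohex-2-en-1-ol | C=CC[C@@]1(O)CCCC=C1C | intermediate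
3 | tertiary chloro carbocation from 2, the open form of the chloronium ion (not isolated) | C=CC[C@@]1(O)CCC[C@H](Cl)[C+]1C | intermediate
4 | (2S,3S)-3-chloro-2-methyl-2-(prop-2-en-1-yl)cyclohexan-1-one | O=C1[C@](C)(CC=C)[C@@H](Cl)CCC1 | intermediate
5 | lithium enolate of 4 (not isolated) | [Li+].[O-]C1=CCC[C@H](Cl)[C@@]1(C)CC=C | intermediate
6 | (2S,3S)-3-chloro-2,6-dimethyl-2-(prop-2-en-1-yl)cyclohexan-1-one (both C6 epimers) | O=C1[C@](C)(CC=C)[C@@H](Cl)CCC1C | intermediate
7 | (5S,6S)-5-chloro-2,6-dimethyl-6-(prop-2-en-1-yl)cyclohex-2-en-1-one | O=C1C(C)=CC[C@H](Cl)[C@@]1(C)CC=C | intermediate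
8 | ethyl 2-[(5S,6S)-5-chloro-1-hydroxy-2,6-dimethyl-6-(prop-2-en-1-yl)cyclohex-2-en-1-yl]acetate (both C1 epimers) | CCOC(=O)CC1(O)C(C)=CC[C@H](Cl)[C@@]1(C)CC=C | intermediate
9 | ethyl 2-[(5S,6S)-5-chloro-2,6-dimethyl-3-oxo-6-(prop-2-en-1-yl)cyclohex-1-en-1-yl]acetate | CCOC(=O)CC1=C(C)C(=O)C[C@H](Cl)[C@@]1(C)CC=C | intermediate
10 | ethyl 2-[(1R,5S,6S)-5-chloro-3-{[dimethyl(phenyl)silyl]oxy}-2,6-dimethyl-6-(prop-2-en-1-yl)cyclohex-2-en-1-yl]acetate | CCOC(=O)C[C@H]1[C@](C)(CC=C)[C@@H](Cl)CC(O[Si](C)(C)c2ccccc2)=C1C | intermediate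
11 | 2-[(1R,5S,6S)-5-chloro-3-{[dimethyl(phenyl)silyl]oxy}-2,6-dimethyl-6-(prop-2-en-1-yl)cyclohex-2-en-1-yl]acetaldehyde | O=CC[C@H]1[C@](C)(CC=C)[C@@H](Cl)CC(O[Si](C)(C)c2ccccc2)=C1C | intermediate
12 | methyl 2-(diethoxyphosphoryl)acetate | COC(=O)CP(=O)(OCC)OCC | starting material
13 | 2,2-dimethoxyacetaldehyde | COC(OC)C=O | starting material
14 | methyl 2-(diethoxyphosphoryl)-4,4-dimethoxybut-2-enoate (E/Z mixture) | COC(OC)C=C(C(=O)OC)P(=O)(OCC)OCC | intermediate
15 | tetrabutylammonium C8a enolate freed from 11 (not isolated) | CCCC[N+](CCCC)(CCCC)CCCC.O=CC[C@H]1[C@](C)(CC=C)[C@@H](Cl)CC([O-])=C1C | intermediate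
16 | phosphonate-stabilised carbanion of the Michael adduct of 15 and 14, tetrabutylammonium salt (not isolated) | CCCC[N+](CCCC)(CCCC)CCCC.O=CC[C@H]1[C@](C)(CC=C)[C@@H](Cl)CC(=O)[C@]1(C)[C@@H](C(OC)OC)[C-](C(=O)OC)P(=O)(OCC)OCC | intermediate
17 | methyl (1R,4aR,5S,6S,8aS)-6-chloro-1-(dimethoxymethyl)-5,8a-dimethyl-8-oxo-5-(prop-2-en-1-yl)-1,4,4a,5,6,7,8,8a-octahydronaphthalene-2-carboxylate | COC(=O)C1=CC[C@H]2[C@](C)(CC=C)[C@@H](Cl)CC(=O)[C@]2(C)[C@H]1C(OC)OC | intermediate
18 | methyl (1R,4aR,5S,6S,8S,8aS)-6-chloro-1-(dimethoxymethyl)-8-hydroxy-5,8a-dimethyl-5-(prop-2-en-1-yl)-1,4,4a,5,6,7,8,8a-octahydronaphthalene-2-carboxylate | COC(=O)C1=CC[C@H]2[C@](C)(CC=C)[C@@H](Cl)C[C@H](O)[C@]2(C)[C@H]1C(OC)OC | intermediate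
19 | 2-methylbut-3-en-2-ol | CC(C)(O)C=C | starting material
20 | methyl (1R,4aR,5S,6S,8S,8aS)-6-chloro-1-(dimethoxymethyl)-8-hydroxy-5-[(2E)-4-hydroxy-4-methylpent-2-en-1-yl]-5,8a-dimethyl-1,4,4a,5,6,7,8,8a-octahydronaphthalene-2-carboxylate | COC(=O)C1=CC[C@H]2[C@](C)(C/C=C/C(C)(C)O)[C@@H](Cl)C[C@H](O)[C@]2(C)[C@H]1C(OC)OC | intermediate
21 | methyl (1R,4aR,5S,6S,8S,8aS)-6-chloro-1-formyl-8-hydroxy-5-[(2E)-4-hydroxy-4-methylpent-2-en-1-yl]-5,8a-dimethyl-1,4,4a,5,6,7,8,8a-octahydronaphthalene-2-carboxylate (CNP0167913.1) | COC(=O)C1=CC[C@H]2[C@](C)(C/C=C/C(C)(C)O)[C@@H](Cl)C[C@H](O)[C@]2(C)[C@H]1C=O | target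

**Step count and risks**

Total steps: 13. Longest linear sequence: 12 steps (steps 1–8 and 10–13); step 9 is a one-step side branch to 14.

Most likely to fail, step 10. The freed enolate may be quenched by proton transfer from the enolisable aldehyde, or consumed by intermolecular aldol addition, before it adds to the acceptor at the congested C8a. The Michael adduct may also revert without cyclising, the facial selectivity at C8a or the C1 ratio may erode, or HCl may be lost from the β-chloro ketone. The fallback separates the two bond formations and sets out from compound 10. iBu2AlH (2.5 equiv, −78 → 0 °C) should reduce the ester to 2-[(1R,5S,6S)-5-chloro-3-{[dimethyl(phenyl)silyl]oxy}-2,6-dimethyl-6-(prop-2-en-1-yl)cyclohex-2-en-1-yl]ethan-1-ol F6. Bu4N[Ph3SiF2] and 14 in THF should then effect the Michael addition alone, since no aldehyde is present, and give after protonation the keto phosphonate alcohol F7; diastereomers at C8a or C1 would be separated here. Dess–Martin periodinane with NaHCO3 should give the keto phosphonate aldehyde F8. LiCl and iPr2NEt in MeCN (Masamune–Roush conditions) should then close ring A, returning to the route at compound 17.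

Second, step 7. Hydride transfer to the tetrasubstituted β-carbon next to the quaternary C5 may be too slow, so that 1,2-reduction or deprotonation of the acidic CH2CO2Et group takes over, or the hydride may be delivered to the wrong face. The fallback changes to electron-transfer reduction with thermodynamic protonation and sets out from compound 9. SmI2, HMPA and tBuOH in THF at −78 °C should give the saturated keto ester F3, with axial protonation at C4a and the chloride inert. Me3SiOTf and Et3N in CH2Cl2 (−78 → 0 °C, equilibrating) should give the more substituted trimethylsilyl enol ether F4; the equatorial chloride is poorly aligned for elimination. iBu2AlH at −78 °C should give the aldehyde F5, the trimethylsilyl analogue of 11, which is taken through step 10 and returns to the route at compound 17.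

Third, step 2. The chloronium ion may be captured by the hydroxyl group, a ring bond may migrate instead of the allyl group, the terminal alkene may be chlorinated, or the tertiary allylic alcohol may ionise. The fallback replaces the chloronium shift by an epoxide-based semipinacol shift followed by stereoretentive chlorination and sets out from compound 2. VO(acac)2 and tBuOOH should give the hydroxyl-directed syn epoxy alcohol (1S,2S,6S)-1-methyl-2-(prop-2-en-1-yl)-7-oxabicyclo[4.1.0]heptan-2-ol F1. BF3·OEt2 in CH2Cl2 at −78 °C should induce the anti 1,2-allyl shift to (2R,3S)-3-hydroxy-2-methyl-2-(prop-2-en-1-yl)cyclohexan-1-one F2, with the hydroxyl group cis to methyl. SOCl2 followed by catalytic TiCl4 should convert the chlorosulfite into the chloride with retention (front-side delivery), returning to the route at compound 4.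

Further compounds
F1 | step 2 | (1S,2S,6S)-1-methyl-2-(prop-2-en-1-yl)-7-oxabicyclo[4.1.0]heptan-2-ol | C=CC[C@@]1(O)CCC[C@@H]2O[C@]12C
F2 | step 2 | (2R,3S)-3-hydroxy-2-methyl-2-(prop-2-en-1-yl)cyclohexan-1-one | O=C1[C@](C)(CC=C)[C@@H](O)CCC1
F3 | step 7 | ethyl 2-[(1R,5S,6S)-5-chloro-2,6-dimethyl-3-oxo-6-(prop-2-en-1-yl)cyclohexyl]acetate (both C2 epimers) | CCOC(=O)C[C@H]1[C@](C)(CC=C)[C@@H](Cl)CC(=O)C1C
F4 | step 7 | ethyl 2-[(1R,5S,6S)-5-chloro-2,6-dimethyl-6-(prop-2-en-1-yl)-3-[(trimethylsilyl)oxy]cyclohex-2-en-1-yl]acetate | CCOC(=O)C[C@H]1[C@](C)(CC=C)[C@@H](Cl)CC(O[Si](C)(C)C)=C1C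
F5 | step 7 | 2-[(1R,5S,6S)-5-chloro-2,6-dimethyl-6-(prop-2-en-1-yl)-3-[(trimethylsilyl)oxy]cyclohex-2-en-1-yl]acetaldehyde | O=CC[C@H]1[C@](C)(CC=C)[C@@H](Cl)CC(O[Si](C)(C)C)=C1C
F6 | step 10 | 2-[(1R,5S,6S)-5-chloro-3-{[dimethyl(phenyl)silyl]oxy}-2,6-dimethyl-6-(prop-2-en-1-yl)cyclohex-2-en-1-yl]ethan-1-ol | OCC[C@H]1[C@](C)(CC=C)[C@@H](Cl)CC(O[Si](C)(C)c2ccccc2)=C1C
F7 | step 10 | keto phosphonate alcohol, the protonated Michael adduct of F6 and 14 (ring B cyclohexanone with 2-hydroxyethyl on C4a and the phosphonoacetate chain on C8a; epimers at the phosphonate carbon) | OCC[C@H]1[C@](C)(CC=C)[C@@H](Cl)CC(=O)[C@]1(C)[C@@H](C(OC)OC)C(C(=O)OC)P(=O)(OCC)OCC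
F8 | step 10 | keto phosphonate aldehyde obtained by oxidation of F7 | O=CC[C@H]1[C@](C)(CC=C)[C@@H](Cl)CC(=O)[C@]1(C)[C@@H](C(OC)OC)C(C(=O)OC)P(=O)(OCC)OCC
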